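**Retrosynthetic overview**

1. Last disconnection: the ArCH2–ring A bond. Ring B (bought as phlorobutyrophenone, then O-methylated) adds as a carbon nucleophile to the 2-methylene trione released from a CH2OMe handle on ring A.
2. The quaternary (R) carbon of ring A comes from an aromatic precursor by a chelation-controlled, enantioselective dearomative Claisen shift of an O-allyl group; cross-metathesis then turns allyl into prenyl.
3. That arene is made in one operation from 3-allyloxy-2-methylcyclobutenone and a siloxyalkyne. The ring carbonyl carbon lying between the acyl-bearing and the CH2Ar-bearing carbons is joined to the CH2-bearing alkyne carbon, and the siloxy alkyne carbon is joined to the methyl-bearing (later quaternary) carbon.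
4. Enabling feature: ring A (the six-membered carbocycle with the quaternary carbon) is a dearomatised phloroglucinol with oxygen on every second ring carbon. Its C(OH)=C(CH2Ar) enol unit is therefore a siloxyalkyne in disguise and the adjoining ring C=O carbon a ketene carbon; the annulation leaves the three oxygens distinct (OH, OSi, O-allyl).
5. Ring order: ring A is the only ring constructed (step 5); ring B is carried in intact and attached in the last step.

Key step: step 5

Assumption: the target is one drawn tautomer of a freely equilibrating enolised triketone; its only stereocentre is the quaternary ring carbon, which is (R), and intermediates are drawn in whichever tautomer is convenient.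

**Route**

Step 1
Reactants: 1 3-methoxyprop-1-yne
Product: 4 triisopropyl[(3-methoxyprop-1-yn-1-yl)oxy]silane, via lithium acetylide 2 (not isolated), via lithium ynolate 3 (not isolated)
Conditions: LiN(SiMe3)2 (2.1 equiv), t-BuOOH (1.05 equiv), THF, −78 to 0 °C; then i-Pr3SiOTf, −78 °C to rt
Reagents that add atoms: tert-butyl hydroperoxide CC(C)(C)OO; triisopropylsilyl trifluoromethanesulfonate CC(C)[Si](OS(=O)(=O)C(F)(F)F)(C(C)C)C(C)C
Why: Oxygen transfer from lithium tert-butyl peroxide to the lithium acetylide gives the ynolate, which the bulky silyl triflate traps on oxygen (known siloxyalkyne synthesis from terminal alkynes).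

Step 2
Reactants: 5 1-ethoxyprop-1-yne; 6 trichloroacetyl chloride
Product: 8 4,4-dichloro-3-ethoxy-2-methylcyclobut-2-en-1-one, via dichloroketene 7 (not isolated)
Conditions: activated Zn dust, Et2O/DME, rt, slow addition of 6
Reagents that add atoms: none
Why: Ketene–alkyne [2+2] cycloaddition; the nucleophilic methyl-bearing carbon of the ynol ether bonds to the ketene carbonyl carbon, which fixes the 2-methyl-3-ethoxy pattern.

Step 3
Reactants: 8 4,4-dichloro-3-ethoxy-2-methylcyclobut-2-en-1-one
Product: 9 3-ethoxy-2-methylcyclobut-2-en-1-one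
Conditions: Zn dust, AcOH, TMEDA, EtOH, 0 °C to rt
Reagents that add atoms: none
Why: Standard reductive dechlorination of a dichloroketene adduct through its zinc enolate; the amine buffer protects the vinylogous ester.

Step 4
Reactants: 9 3-ethoxy-2-methylcyclobut-2-en-1-one; 10 prop-2-en-1-ol
Product: 11 2-methyl-3-(prop-2-en-1-yloxy)cyclobut-2-en-1-one
Conditions: 10 (5 equiv), camphorsulfonic acid (5 mol %), benzene, 60 °C, 4 Å MS (ethanol removed)
Reagents that add atoms: none
Why: Acid-catalysed vinylogous transesterification (addition–elimination at the alkoxy-bearing carbon), driven by excess allyl alcohol and removal of ethanol.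

Step 5
Reactants: 11 2-methyl-3-(prop-2-en-1-yloxy)cyclobut-2-en-1-one; 4 triisopropyl[(3-methoxyprop-1-yn-1-yl)oxy]silane
Product: 16 5-(allyloxy)-2-(methoxymethyl)-4-methyl-3-[(triisopropylsilyl)oxy]phenol, via vinylketene 12 (not isolated), via vinylcyclobutenone 13 (not isolated), via dienylketene 14 (not isolated), via cyclohexadienone 15 (not isolated)
Conditions: 4 (1.2 equiv), toluene, 110 °C, sealed tube
Reagents that add atoms: none
Why: Heating opens cyclobutenone 11 by a thermal 4π electrocyclic reaction to vinylketene 12, whose ketene carbon is attacked by the CH2OMe-bearing carbon of siloxyalkyne 4 in a regioselective [2+2] cycloaddition to give 13; a second 4π opening gives dienylketene 14, and a thermal disrotatory 6π electrocyclisation closes the six-membered ring to 15, which tautomerises to phenol 16. The closest known reaction type is the Danheiser benzannulation of cyclobutenones with siloxyalkynes, which gives resorcinol monosilyl ethers with the alkyne substituent between the new OH and the OSi group. Net, the alkyne is inserted between the carbonyl carbon and the methyl-bearing sp2 carbon of 11: the former carbonyl carbon is joined to the CH2OMe-bearing alkyne carbon and the siloxy alkyne carbon to the methyl-bearing carbon, while the old four-ring bond between C=O and CH2 is broken and re-made in the 6π step. Ring A is thus closed in the six-electron electrocyclic mode (the transient four-membered ring of 13 by [2+2]); no stereocentre is created, because the quaternary carbon of racemic 13 is lost on ring opening and 16 is achiral. The selectivity needed is the orientation of the [2+2] step, fixed by the polarisation of the ynol silyl ether (carbon beta to oxygen nucleophilic, central ketene carbon electrophilic), together with fast capture of 12, secured by the high ketenophilicity of siloxyalkynes. The result is a phloroglucinol with three distinct oxygens (free OH, O-silyl, O-allyl) and one free ring position, as the following steps require.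

Step 6
Reactants: 16 5-(allyloxy)-2-(methoxymethyl)-4-methyl-3-[(triisopropylsilyl)oxy]phenol
Product: 17 3-(allyloxy)-2-bromo-6-(methoxymethyl)-4-methyl-5-[(triisopropylsilyl)oxy]phenol
Conditions: NBS (1.0 equiv), CH2Cl2, −78 to 0 °C
Reagents that add atoms: N-bromosuccinimide O=C1CCC(=O)N1Br
Why: Electrophilic bromination of a very electron-rich phenol at its only free ring position, much faster than attack on the allyl double bond.

Step 7
Reactants: 17 3-(allyloxy)-2-bromo-6-(methoxymethyl)-4-methyl-5-[(triisopropylsilyl)oxy]phenol; 18 N-methoxy-N-methylhexanamide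
Product: 20 1-[2-(allyloxy)-6-hydroxy-5-(methoxymethyl)-3-methyl-4-(triisopropylsilyloxy)phenyl]hexan-1-one, via dilithio species 19 (not isolated)
Conditions: n-BuLi (2.2 equiv), THF, −78 °C; then 18, −78 to 0 °C; aq NH4Cl
Reagents that add atoms: none
Why: Deprotonation of the phenol and bromine–lithium exchange give an aryllithium that the Weinreb amide acylates only to the ketone stage; the low temperature prevents carbolithiation of the allyl ether, and no Lewis acid touches the benzylic ether.

Step 8
Reactants: 20 1-[2-(allyloxy)-6-hydroxy-5-(methoxymethyl)-3-methyl-4-(triisopropylsilyloxy)phenyl]hexan-1-one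
Product: 21 1-[2-(allyloxy)-6-(tert-butyldimethylsilyloxy)-5-(methoxymethyl)-3-methyl-4-(triisopropylsilyloxy)phenyl]hexan-1-one
Conditions: NaH (1.05 equiv), t-BuMe2SiCl, THF, 0 °C to rt
Reagents that add atoms: tert-butyldimethylsilyl chloride CC(C)(C)[Si](C)(C)Cl
Why: Silylation of the sodium phenoxide caps the hydrogen-bonded OH, so that in step 9 the ketone oxygen can chelate only together with the allyl ether oxygen.

Step 9
Reactants: 21 1-[2-(allyloxy)-6-(tert-butyldimethylsilyloxy)-5-(methoxymethyl)-3-methyl-4-(triisopropylsilyloxy)phenyl]hexan-1-one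
Product: 22 (6R)-6-allyl-3-(tert-butyldimethylsilyloxy)-2-hexanoyl-4-(methoxymethyl)-6-methyl-5-(triisopropylsilyloxy)cyclohexa-2,4-dien-1-one
Conditions: Cu(OTf)2 (10 mol %), t-Bu-box [2,2'-isopropylidenebis(4-tert-butyl-2-oxazoline)] (12 mol %), 4 Å MS, CH2Cl2, 0 °C to rt
Reagents that add atoms: none
Why: Proposed new method: the cationic Cu(box) complex (divalent copper) should bind the ketone oxygen and the neighbouring allyl ether oxygen of 21 as a six-membered chelate, which polarises the O–allyl bond and triggers a chair-like [3,3] shift to the only ortho carbon that is not acylated (the methyl-bearing one), the loss of aromaticity being offset by the chelated vinylogous ester formed; the C2-symmetric ligand shields one face of the arene, so the allyl group reaches one face of the prochiral methyl-bearing carbon and the (R) centre is set under catalyst control (the ligand antipode that gives (R) is fixed in a first run); plain allyl is used instead of prenyl because it resists ionisation and a [3,3] shift of a prenyl ether would give the reverse-prenyl chain; the closest known reaction types are the Cu(box)-catalysed enantioselective Claisen rearrangement of 2-alkoxycarbonyl allyl vinyl ethers and the chiral-copper-catalysed dearomative Claisen rearrangement of allyl 2-naphthyl ethers bearing a chelating carbonyl group next to the ether oxygen.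

Step 10
Reactants: 22 (6R)-6-allyl-3-(tert-butyldimethylsilyloxy)-2-hexanoyl-4-(methoxymethyl)-6-methyl-5-(triisopropylsilyloxy)cyclohexa-2,4-dien-1-one; 23 2-methylbut-2-ene
Product: 24 (6R)-3-(tert-butyldimethylsilyloxy)-2-hexanoyl-4-(methoxymethyl)-6-methyl-6-(3-methylbut-2-en-1-yl)-5-(triisopropylsilyloxy)cyclohexa-2,4-dien-1-one
Conditions: second-generation Grubbs catalyst (5 mol %), 23 (excess, co-solvent), CH2Cl2, 40 °C
Reagents that add atoms: none
Why: Olefin cross-metathesis of the terminal allyl group with 2-methylbut-2-ene is the standard allyl-to-prenyl conversion; the quaternary stereocentre is not involved.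

Step 11
Reactants: 24 (6R)-3-(tert-butyldimethylsilyloxy)-2-hexanoyl-4-(methoxymethyl)-6-methyl-6-(3-methylbut-2-en-1-yl)-5-(triisopropylsilyloxy)cyclohexa-2,4-dien-1-one
Product: 25 (4R)-2-hexanoyl-3,5-dihydroxy-6-(methoxymethyl)-4-methyl-4-(3-methylbut-2-en-1-yl)cyclohexa-2,5-dien-1-one
Conditions: Bu4NF (2.2 equiv), AcOH (2.5 equiv), THF, 0 °C
Reagents that add atoms: none
Why: Fluoride cleaves both vinylogous silyl esters; the acetic acid buffer keeps the enolate protonated so that methoxide is not expelled from the CH2OMe handle, and the quaternary centre cannot epimerise.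

Step 12
Reactants: 26 1-(2,4,6-trihydroxyphenyl)butan-1-one
Product: 27 1-(2,6-dihydroxy-4-methoxyphenyl)butan-1-one
Conditions: Me2SO4 (1.0 equiv), K2CO3 (1.0 equiv), acetone, rt
Reagents that add atoms: dimethyl sulfate COS(=O)(=O)OC
Why: The para hydroxyl is the most acidic and the only one not hydrogen-bonded to the ketone, so one equivalent of methylating agent reacts there first.

Step 13
Reactants: 25 (4R)-2-hexanoyl-3,5-dihydroxy-6-(methoxymethyl)-4-methyl-4-(3-methylbut-2-en-1-yl)cyclohexa-2,5-dien-1-one; 27 1-(2,6-dihydroxy-4-methoxyphenyl)butan-1-one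
Product: 29 (4R)-6-[(3-butanoyl-2,4-dihydroxy-6-methoxyphenyl)methyl]-2-hexanoyl-3,5-dihydroxy-4-methyl-4-(3-methylbut-2-en-1-yl)cyclohexa-2,5-dien-1-one, via methylene trione 28 (not isolated)
Conditions: 27 (3 equiv), (CF3)2CHOH, 40 °C
Reagents that add atoms: none
Why: The acidic enolised dione loses methanol to give the 2-methylene trione 28 (an ortho-quinone-methide equivalent), which is captured by a free ring carbon of 27 (its two free positions are equivalent) in a Michael-type Friedel–Crafts alkylation, the usual way methylene-bridged acylphloroglucinols are joined; excess 27 limits double alkylation and the quaternary stereocentre is untouched.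

**Compound list**

1 | 3-methoxyprop-1-yne | COCC#C | starting material
2 | lithium 3-methoxyprop-1-ynide (formed in flask) | COCC#C[Li] | intermediate
3 | lithium 3-methoxyprop-1-yn-1-olate (formed in flask) | COCC#CO[Li] | intermediate
4 | triisopropyl[(3-methoxyprop-1-yn-1-yl)oxy]silane | COCC#CO[Si](C(C)C)(C(C)C)C(C)C | intermediate
5 | 1-ethoxyprop-1-yne | CCOC#CC | starting material
6 | trichloroacetyl chloride | ClC(=O)C(Cl)(Cl)Cl | starting material
7 | dichloroketene (formed in flask) | ClC(Cl)=C=O | intermediate
8 | 4,4-dichloro-3-ethoxy-2-methylcyclobut-2-en-1-one | CCOC1=C(C)C(=O)C1(Cl)Cl | intermediate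
9 | 3-ethoxy-2-methylcyclobut-2-en-1-one | CCOC1=C(C)C(=O)C1 | intermediate
10 | prop-2-en-1-ol (allyl alcohol) | OCC=C | starting material
11 | 2-methyl-3-(prop-2-en-1-yloxy)cyclobut-2-en-1-one | C=CCOC1=C(C)C(=O)C1 | intermediate
12 | 3-(allyloxy)-2-methylbuta-1,3-dien-1-one, vinylketene (formed in flask) | C=CCOC(=C)C(C)=C=O | intermediate
13 | 4-[1-(allyloxy)vinyl]-2-(methoxymethyl)-4-methyl-3-(triisopropylsilyloxy)cyclobut-2-en-1-one, racemic (formed in flask) | C=CCOC(=C)C1(C)C(=O)C(COC)=C1O[Si](C(C)C)(C(C)C)C(C)C | intermediate
14 | 5-(allyloxy)-2-(methoxymethyl)-4-methyl-3-(triisopropylsilyloxy)hexa-1,3,5-trien-1-one, dienylketene with ketenyl and vinyl groups cis (formed in flask) | O=C=C(COC)/C(O[Si](C(C)C)(C(C)C)C(C)C)=C(/C)C(=C)OCC=C | intermediate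
15 | 5-(allyloxy)-2-(methoxymethyl)-4-methyl-3-(triisopropylsilyloxy)cyclohexa-2,4-dien-1-one (formed in flask) | O=C1CC(OCC=C)=C(C)C(O[Si](C(C)C)(C(C)C)C(C)C)=C1COC | intermediate
16 | 5-(allyloxy)-2-(methoxymethyl)-4-methyl-3-[(triisopropylsilyl)oxy]phenol | Oc1cc(OCC=C)c(C)c(O[Si](C(C)C)(C(C)C)C(C)C)c1COC | intermediate
17 | 3-(allyloxy)-2-bromo-6-(methoxymethyl)-4-methyl-5-[(triisopropylsilyl)oxy]phenol | Oc1c(Br)c(OCC=C)c(C)c(O[Si](C(C)C)(C(C)C)C(C)C)c1COC | intermediate
18 | N-methoxy-N-methylhexanamide | CCCCCC(=O)N(C)OC | starting material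
19 | lithium 3-(allyloxy)-2-lithio-6-(methoxymethyl)-4-methyl-5-(triisopropylsilyloxy)phenoxide (formed in flask) | [Li]Oc1c([Li])c(OCC=C)c(C)c(O[Si](C(C)C)(C(C)C)C(C)C)c1COC | intermediate
20 | 1-[2-(allyloxy)-6-hydroxy-5-(methoxymethyl)-3-methyl-4-(triisopropylsilyloxy)phenyl]hexan-1-one | CCCCCC(=O)c1c(O)c(COC)c(O[Si](C(C)C)(C(C)C)C(C)C)c(C)c1OCC=C | intermediate
21 | 1-[2-(allyloxy)-6-(tert-butyldimethylsilyloxy)-5-(methoxymethyl)-3-methyl-4-(triisopropylsilyloxy)phenyl]hexan-1-one | CCCCCC(=O)c1c(O[Si](C)(C)C(C)(C)C)c(COC)c(O[Si](C(C)C)(C(C)C)C(C)C)c(C)c1OCC=C | intermediate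
22 | (6R)-6-allyl-3-(tert-butyldimethylsilyloxy)-2-hexanoyl-4-(methoxymethyl)-6-methyl-5-(triisopropylsilyloxy)cyclohexa-2,4-dien-1-one | CCCCCC(=O)C1=C(O[Si](C)(C)C(C)(C)C)C(COC)=C(O[Si](C(C)C)(C(C)C)C(C)C)[C@@](C)(CC=C)C1=O | intermediate
23 | 2-methylbut-2-ene | CC=C(C)C | starting material
24 | (6R)-3-(tert-butyldimethylsilyloxy)-2-hexanoyl-4-(methoxymethyl)-6-methyl-6-(3-methylbut-2-en-1-yl)-5-(triisopropylsilyloxy)cyclohexa-2,4-dien-1-one | CCCCCC(=O)C1=C(O[Si](C)(C)C(C)(C)C)C(COC)=C(O[Si](C(C)C)(C(C)C)C(C)C)[C@@](C)(CC=C(C)C)C1=O | intermediate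
25 | (4R)-2-hexanoyl-3,5-dihydroxy-6-(methoxymethyl)-4-methyl-4-(3-methylbut-2-en-1-yl)cyclohexa-2,5-dien-1-one | CCCCCC(=O)C1=C(O)[C@](C)(CC=C(C)C)C(O)=C(COC)C1=O | intermediate
26 | 1-(2,4,6-trihydroxyphenyl)butan-1-one (phlorobutyrophenone) | CCCC(=O)c1c(O)cc(O)cc1O | starting material
27 | 1-(2,6-dihydroxy-4-methoxyphenyl)butan-1-one | CCCC(=O)c1c(O)cc(OC)cc1O | intermediate
28 | 2-hexanoyl-3-hydroxy-4-methyl-4-(3-methylbut-2-en-1-yl)-6-methylidenecyclohex-2-ene-1,5-dione, same spatial arrangement at the quaternary carbon as 25 (formed in flask) | CCCCCC(=O)C1=C(O)[C@](C)(CC=C(C)C)C(=O)C(=C)C1=O | intermediate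
29 | (4R)-6-[(3-butanoyl-2,4-dihydroxy-6-methoxyphenyl)methyl]-2-hexanoyl-3,5-dihydroxy-4-methyl-4-(3-methylbut-2-en-1-yl)cyclohexa-2,5-dien-1-one (CNP0219674.1) | CCCCCC(=O)C1=C(O)[C@](C)(CC=C(C)C)C(O)=C(Cc2c(OC)cc(O)c(C(=O)CCC)c2O)C1=O | target

**Step count and risks**

Total steps: 13. Longest linear sequence: 11 steps (steps 2, 3, 4, 5, 6, 7, 8, 9, 10, 11, 13).

Steps most likely to fail:

1. Step 9 (proposed new method). The dearomatising [3,3] shift may need temperatures at which the chelate no longer controls the face, or the allyl ether (or the benzylic methyl ether) may ionise under the Lewis acid and recombine without facial control. The fallback uses known chemistry, sets out from 20 and comes back at 25. Deallylation of 20 (Pd(PPh3)4, morpholine, THF) should give 1-[2,6-dihydroxy-3-(methoxymethyl)-5-methyl-4-(triisopropylsilyloxy)phenyl]hexan-1-one F1. Desilylation (Bu4NF, AcOH) should give the free acylphloroglucinol 1-[2,4,6-trihydroxy-3-(methoxymethyl)-5-methylphenyl]hexan-1-one F2. The classical alkylative dearomatisation of acylphloroglucinols (NaOMe, MeOH, prenyl bromide, 0 °C) should then give racemic 2-hexanoyl-3,5-dihydroxy-6-(methoxymethyl)-4-methyl-4-(3-methylbut-2-en-1-yl)cyclohexa-2,5-dien-1-one F3 after removal of O-alkylated and regioisomeric C-alkylated material. Preparative HPLC on a chiral stationary phase (amylose tris(3,5-dimethylphenylcarbamate)) would then deliver 25.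

2. Step 5 (key step). The donor-substituted cyclobutenone may open too slowly, so that at the temperature needed the allyl vinyl ether unit undergoes its own [3,3] shift or the ortho-hydroxybenzyl ether product loses methanol. The fallback sets out from allyl alcohol 10 and siloxyalkyne 4 and comes back at 16; it makes vinylketene 12 at room temperature without a cyclobutenone. Base-catalysed addition (cat. NaH, THF) of 10 to commercial ethyl 2-methylbuta-2,3-dienoate F4 should give ethyl 3-(allyloxy)-2-methylbut-2-enoate F5. Saponification (LiOH, aq THF) gives 3-(allyloxy)-2-methylbut-2-enoic acid F6, and oxalyl chloride (cat. DMF) gives 3-(allyloxy)-2-methylbut-2-enoyl chloride F7. 1,4-Dehydrochlorination of F7 with Et3N in the presence of 4 (toluene, rt) generates 12, which is captured as 13, and warming to 80 °C completes the electrocyclic cascade to 16.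

3. Step 13. The methylene trione 28 may be lost by self-condensation or loss of formaldehyde, 27 may be alkylated twice, or the prenyl group may close onto a neighbouring enol oxygen. The fallback sets out from 24 and comes back at 29; the bridge is made before the silyl groups are removed, so no free enol is present. BF3·OEt2 (CH2Cl2, −78 °C) should ionise the allylic methyl ether of 24 to a silyloxy-stabilised cation that alkylates 27 in a Friedel–Crafts reaction, giving (6R)-4-[(3-butanoyl-2,4-dihydroxy-6-methoxyphenyl)methyl]-3-(tert-butyldimethylsilyloxy)-2-hexanoyl-6-methyl-6-(3-methylbut-2-en-1-yl)-5-(triisopropylsilyloxy)cyclohexa-2,4-dien-1-one F8. Bu4NF/AcOH (THF, 0 °C) then gives 29.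

**Further compounds**

F1 | step 9 | 1-[2,6-dihydroxy-3-(methoxymethyl)-5-methyl-4-(triisopropylsilyloxy)phenyl]hexan-1-one | CCCCCC(=O)c1c(O)c(COC)c(O[Si](C(C)C)(C(C)C)C(C)C)c(C)c1O
F2 | step 9 | 1-[2,4,6-trihydroxy-3-(methoxymethyl)-5-methylphenyl]hexan-1-one | CCCCCC(=O)c1c(O)c(COC)c(O)c(C)c1O
F3 | step 9 | racemic 2-hexanoyl-3,5-dihydroxy-6-(methoxymethyl)-4-methyl-4-(3-methylbut-2-en-1-yl)cyclohexa-2,5-dien-1-one | CCCCCC(=O)C1=C(O)C(C)(CC=C(C)C)C(O)=C(COC)C1=O
F4 | step 5 | ethyl 2-methylbuta-2,3-dienoate (purchased) | C=C=C(C)C(=O)OCC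
F5 | step 5 | ethyl 3-(allyloxy)-2-methylbut-2-enoate (double-bond isomers) | CCOC(=O)C(C)=C(C)OCC=C
F6 | step 5 | 3-(allyloxy)-2-methylbut-2-enoic acid | OC(=O)C(C)=C(C)OCC=C
F7 | step 5 | 3-(allyloxy)-2-methylbut-2-enoyl chloride | ClC(=O)C(C)=C(C)OCC=C
F8 | step 13 | (6R)-4-[(3-butanoyl-2,4-dihydroxy-6-methoxyphenyl)methyl]-3-(tert-butyldimethylsilyloxy)-2-hexanoyl-6-methyl-6-(3-methylbut-2-en-1-yl)-5-(triisopropylsilyloxy)cyclohexa-2,4-dien-1-one | CCCCCC(=O)C1=C(O[Si](C)(C)C(C)(C)C)C(Cc2c(OC)cc(O)c(C(=O)CCC)c2O)=C(O[Si](C(C)C)(C(C)C)C(C)C)[C@@](C)(CC=C(C)C)C1=O
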